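All runs stem from a simulated flask with constants of no real substance, noise included.

The meeting had one question: after 4.0 h, how much product stands in the south-east, south-west and east flasks, which differ only in temperature, and does it outweigh the trapped intermediate?

| flask | substrate | coupling partner | capture agent | free catalyst | impurity | added ligand | temperature | remark | time |
|---|---|---|---|---|---|---|---|---|---|
| dusk | 0.045 M | 1.05 equiv | 9.1 mM | 1.2 mol% | 0.46 mM | 2.8 mM | 35 °C | run made earlier |  |
| midnight | 0.18 M | 1.05 equiv | 9.1 mM | 1.2 mol% | 0.46 mM | 2.8 mM | 48 °C | run made earlier |  |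
| south-east | 0.091 M | 1.05 equiv | 9.10 mM | 1.2 mol% | 0.46 mM | 2.8 mM | 56 °C |  | 4.0 h |
| south-west | 0.091 M | 1.05 equiv | 9.10 mM | 1.2 mol% | 0.46 mM | 2.8 mM | 48 °C |  | 4.0 h |
| east | 0.091 M | 1.05 equiv | 9.10 mM | 1.2 mol% | 0.46 mM | 2.8 mM | 40 °C |  | 4.0 h |

| run | time / h | product / % |
|---|---|---|
| dusk | 0.200 | 2.4 |
| dusk | 0.333 | 1.4 |
| dusk | 0.417 | 2.7 |
| dusk | 0.667 | 2.7 |
| dusk | 1.00 | 3.7 |
| dusk | 1.50 | 3.2 |
| dusk | 2.50 | 2.6 |
| midnight | 0.133 | 20.6 |
| midnight | 0.333 | 32.6 |
| midnight | 0.667 | 40.9 |
| midnight | 1.00 | 43.6 |
| midnight | 1.33 | 45.5 |
| midnight | 2.00 | 48.6 |
| midnight | 2.50 | 50.4 |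

(readings scatter by 0.5 percentage points)

* which of the two there is more of at the end, south-east (trapped intermediate / product)
* which of the two there is more of at the end, south-west (trapped intermediate / product)
* which of the two there is more of at the end, east (trapped intermediate / product)
* product at the end, in percent of the substrate charged, south-east
* product at the end, in percent of the substrate charged, south-west
* product at the end, in percent of the substrate charged, east



The first speaker set the earlier runs side by side on the blackboard. Dusk read 3.2% at 1.50 h and stayed flat, while midnight read 50.4% at 2.50 h and was still creeping up. She argued that the impurity takes free catalyst one for one, so the number to watch is one minus the impurity charge over the catalyst charge. This comes to 14.8% in dusk and 78.7% in midnight. In the new flasks it comes to 57.9%, and she called this the live share of the catalyst.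

The second speaker divided product by live catalyst, both as fractions of the substrate charged, to get rounds per live catalyst, the turnover number. The readings give 18.0 for dusk and 53.4 for midnight. These differ, but so do the temperatures, 35 °C against 48 °C, and the substrate charges, 0.045 M against 0.18 M, so he would carry a turnover number only between flasks at one temperature.

That left south-west, which stands at midnight's temperature. My own reckoning, given to the meeting, put midnight's rounds on south-west's live catalyst and reached 37.1%. It was noted that south-west runs longer than midnight's last reading and is thinner in substrate, and that the reckoning takes no account of either difference.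

The forecast, made from the same runs, also let the impurity poison the catalyst. It named product as the larger in each flask and gave 33% for south-east, 27% for south-west (between 16% and 40%) and 19% for east, adding “The temperature dependence is only a rough guess”. For south-west my reckoning stood higher than the forecast.

South-east gave 49.1%, south-west 32.8% and east 23.2%, with product ahead of trapped intermediate in each; south-west fell below my reckoning and above the forecast.

    coupling partner + catalyst intermediate A → catalyst intermediate B (k = 45.0 M⁻¹ min⁻¹, Ea = 38.0 kJ mol⁻¹)
    substrate + free catalyst → catalyst intermediate A (k = 33.0 M⁻¹ min⁻¹, Ea = 38.0 kJ mol⁻¹)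
    catalyst intermediate B + capture agent → trapped intermediate (k = 20.0 M⁻¹ min⁻¹, Ea = 39.0 kJ mol⁻¹)
    free catalyst + added ligand ⇌ idle complex (K = 6700 M⁻¹, k = 14.0 M⁻¹ min⁻¹, Ea = 63.0 kJ mol⁻¹, ΔH = −48.0 kJ mol⁻¹)
    catalyst intermediate B → free catalyst + product (k = 8.90 min⁻¹, Ea = 80.0 kJ mol⁻¹)
    free catalyst + impurity → spent catalyst (k = 16000 M⁻¹ min⁻¹, Ea = 51.0 kJ mol⁻¹)
    (constants at 40 °C)

In south-west, with impurity at 0%, spent catalyst stands at 42.1% of the catalyst charged, against the 42.1% that the live share leaves for it. East with 4.8 mol% of free catalyst has a live share of 89.5%, and its spent catalyst stands at 10.5%. Its live catalyst is 6.18 times that of east, and it gives 96.9% of product against 23.2%.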